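Germacrane numbering is used: ring C1–C10, lactone carbons C11–C13, methyls C14/C15. Retrosynthetic cuts, in order: the O9 protecting group and the O6 tigloyl group. Then C11–C12 and C7–C8 together with the lactone C12–O8 bond, which opens the γ-lactone and the cyclodecane at once to an acyclic allenyl aldehyde and CO2. Then C6–C7, C5–C6/C4–C15, C10–C14 and C8–C9.
Enabling feature: C7–C8 is the bond shared by the lactone ring and the ten-membered ring. C13=C11–C7 is the allyl-transposed form of a terminal allene C7=C11=C13 whose central carbon carries the carboxyl carbon C12, and C8–O8 is a former aldehyde.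
Forward: the C8–C6 chain grows linearly from hepta-1,6-diyne (C8 and C6 from formaldehyde, C14 and C15 from Me3Al, C7/C11/C13 from allenyltributylstannane). The oxirane is the first ring, cyclodecane and lactone arise together, and the tiglate and the free 9-OH come last.
Stereochemistry: C9/C10 come from a Sharpless epoxidation (L-(+)-DET) and an invertive methyl opening. C4/C5 come from a second Sharpless epoxidation (D-(−)-DET), C6 from a reagent-controlled allenylboration, and C7/C8 from substrate control by C6 and C9 in the key step.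

Key step: step 12

Assumption: the (R,R)-configured bis-sulfonamide controller of step 9 is taken to deliver the C3 unit to the Re face of the epoxy aldehyde carbonyl (C6), the sense it shows with simple aldehydes. Should the sense be the reverse, the equally available (S,S)-controller is used with no other change.

Step 1
Reactants: 1 hepta-1,6-diyne
Product: 2 octa-2,7-diyn-1-ol
Conditions: n-BuLi (0.5 equiv relative to 1), THF, −78 °C; (CH2O)n, −78 °C → rt; H2O
Reagents that add atoms: formaldehyde (as paraformaldehyde), C=O
Why: Monolithiation of the diyne used in excess, followed by acetylide addition to formaldehyde, is a standard hydroxymethylation that installs C8 and forms no stereocentre.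

Step 2
Reactants: 2 octa-2,7-diyn-1-ol
Product: 3 (2E)-oct-2-en-7-yn-1-ol
Conditions: LiAlH4, THF, 0 °C → reflux; H2O, aq. NaOH
Reagents that add atoms: none
Why: Alkoxide-directed trans-hydroalumination (LiAlH4 reduction of propargylic alcohols) should give only the E-alkene and leave the remote, undirected terminal alkyne untouched.

Step 3
Reactants: 3 (2E)-oct-2-en-7-yn-1-ol
Product: 4 [(2S,3S)-3-(pent-4-yn-1-yl)oxiran-2-yl]methanol
Conditions: Ti(OiPr)4 (10 mol %), L-(+)-DET (12 mol %), t-BuOOH, 4 Å MS, CH2Cl2, −20 °C
Reagents that add atoms: tert-butyl hydroperoxide, CC(C)(C)OO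
Why: Sharpless asymmetric epoxidation of an E-allylic alcohol with L-(+)-DET delivers oxygen to the face that gives the (2S,3S)-epoxy alcohol, which fixes C9 and the carbon that becomes C10.

Step 4
Reactants: 4 [(2S,3S)-3-(pent-4-yn-1-yl)oxiran-2-yl]methanol
Product: 5 (2R,3R)-3-methyloct-7-yne-1,2-diol
Conditions: Me3Al (3 equiv), hexane–CH2Cl2, −20 → 0 °C; aq. work-up
Reagents that add atoms: trimethylaluminium, C[Al](C)C
Why: Aluminium-alkoxide-directed opening of a 2,3-epoxy alcohol by Me3Al takes place at the distal carbon (C10) with inversion, so the trans-epoxide should give the 1,2-diol with C9 retained as (R) and the new methyl-bearing C10 as (R).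

Step 5
Reactants: 5 (2R,3R)-3-methyloct-7-yne-1,2-diol
Product: 7 TES/TBS-protected alkynediol, via primary TES ether 6 (not isolated)
Conditions: TESCl (1.05 equiv), imidazole, CH2Cl2, −78 → −20 °C; then TBSOTf, 2,6-lutidine, −78 → 0 °C
Reagents that add atoms: chlorotriethylsilane, CC[Si](Cl)(CC)CC; tert-butyldimethylsilyl triflate, CC(C)(C)[Si](C)(C)OS(=O)(=O)C(F)(F)F
Why: Rate-controlled silylation marks the primary O8 with the labile TES group (the later aldehyde), and the triflate then caps the secondary O9 with the robust, non-chelating TBS group, both by standard silyl ether formation.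

Step 6
Reactants: 7 TES/TBS-protected alkynediol
Product: 9 E-allylic alcohol, via alkenylalane 8 (not isolated)
Conditions: Me3Al (2.5 equiv), Cp2ZrCl2 (25 mol %), CH2Cl2, 0 °C → rt; n-BuLi, hexane–THF, −78 °C; (CH2O)n, → rt; aq. work-up
Reagents that add atoms: trimethylaluminium, C[Al](C)C; formaldehyde (as paraformaldehyde), C=O
Why: Negishi zirconium-catalysed carboalumination adds methyl (C15, to the internal carbon C4) and aluminium (to C5) syn, and hydroxymethylation of the derived alanate with retention should give the E-trisubstituted allylic alcohol with C3 trans to C6.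

Step 7
Reactants: 9 E-allylic alcohol
Product: 10 (2R,3R)-epoxy alcohol
Conditions: Ti(OiPr)4 (10 mol %), D-(−)-DET (12 mol %), t-BuOOH, 4 Å MS, CH2Cl2, −20 °C
Reagents that add atoms: tert-butyl hydroperoxide, CC(C)(C)OO
Why: Sharpless asymmetric epoxidation of this geraniol-type alcohol is reagent-controlled, and D-(−)-DET should set C4 and C5 as (R,R) irrespective of the remote C9/C10 centres.

Step 8
Reactants: 10 (2R,3R)-epoxy alcohol
Product: 11 (2S,3R)-epoxy aldehyde
Conditions: TEMPO (10 mol %), PhI(OAc)2, CH2Cl2, rt
Reagents that add atoms: none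
Why: Oxoammonium (TEMPO/PhI(OAc)2) oxidation stops at the aldehyde, tolerates the oxirane and the silyl ethers, and should not epimerise C5 (the descriptor changes by priority only).

Step 9
Reactants: 11 (2S,3R)-epoxy aldehyde; 12 allenyltributylstannane
Product: 13 (6R)-α-allenol
Conditions: (R,R)-TsNHCH(Ph)CH(Ph)NHTs, BBr3, CH2Cl2, 0 °C → rt, volatiles removed; 12, CH2Cl2, 0 °C → rt; 11, −78 °C; pH 7 buffer
Reagents that add atoms: none
Why: Tin-to-boron exchange with transposition gives a chiral B-propargyl diazaborolidine, which adds through a six-membered chair (SE2') to give the buta-2,3-dienyl carbinol; the controller decides the carbonyl face and thus sets C6 as (R), the erythro relation to C5 (asymmetric allenylboration).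

Step 10
Reactants: 13 (6R)-α-allenol
Product: 14 O6-triethylsilyl ether
Conditions: TESCl, imidazole, CH2Cl2, 0 °C
Reagents that add atoms: chlorotriethylsilane, CC[Si](Cl)(CC)CC
Why: Standard silylation turns O6 into a group that zerovalent nickel cannot ionise, and this helper can later be removed in the presence of the TBS ether.

Step 11
Reactants: 14 O6-triethylsilyl ether
Product: 15 allenyl aldehyde
Conditions: (COCl)2, DMSO, CH2Cl2, −78 → −40 °C; Et3N, −78 → 0 °C
Reagents that add atoms: none
Why: Under Swern conditions a primary TES ether is converted directly into the aldehyde while secondary TES and TBS ethers persist, and the low temperature should keep C9 from epimerising.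

Step 12
Reactants: 15 allenyl aldehyde
Product: 18 bis-silylated trans-fused lactone, via nickelalactone 16 (not isolated), via hydroxy acid 17 (not isolated)
Conditions: Ni(cod)2 (2 equiv), DBU (8 equiv), CO2 (1 atm), THF, 0 °C, 15 added over 12 h (final 2 mM), → rt; AcOH, 0 °C → rt
Reagents that add atoms: carbon dioxide, O=C=O
Why: Proposed new method: zerovalent nickel couples CO2 oxidatively with the unhindered terminal C11=C13 π bond of the allene, which places C12 on the central carbon C11 and nickel on C13 (nickelalactone 16, a 2-carboxylato-allylnickel whose E and Z σ-forms interconvert through the η3 form), and this allylnickel then adds with allyl transposition through C7 to the nickel-bound aldehyde C8 in a six-membered chair before acetic acid frees hydroxy acid 17, which lactonises. The closest known reaction type is the nickel-promoted carboxylation/cyclisation cascade of allenyl aldehydes under CO2 (five- and six-membered carbocycles) together with the intermolecular sequential addition of CO2 and aldehydes to terminal allenes; new here is the ten-membered closure, which is modelled on the Barbier and Nozaki–Hiyama macrocyclisations of 2-(alkoxycarbonyl)allyl metals onto aldehydes. The cyclodecane closes by 10-exo-trig attack of C7 on the C8 carbonyl (C11=C13 ends exocyclic), the lactone by 5-exo-trig acyl substitution of O8 at C12. C8 is set by C9 (polar Felkin–Anh attack anti to the non-chelating OTBS group, giving the 8,9-anti pattern), C7 is set by C6 (H6 in the allyl plane to minimise A1,3 strain, the aldehyde approaching anti to the C6–O bond), and the 7,8-anti (trans-lactone) relation follows from the chair of the E σ-allyl form with C6 and C9 equatorial, the only arrangement in which both substrate preferences are met. The step needs C12 on C11 and C8 on C7 rather than C13, cyclisation rather than oligomerisation, and an intact C6–O bond: the first two are intrinsic to the central-carbon carboxylation of terminal allenes and to the SE2' reactivity of allyl metals, the third is served by slow addition at high dilution while CO2 stays in large excess so that only the ring closure is concentration-sensitive, and the last by the silyl ether at O6, which is no leaving group towards zerovalent nickel.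

Step 13
Reactants: 18 bis-silylated trans-fused lactone
Product: 19 6-hydroxy lactone (9-OTBS)
Conditions: HF·pyridine, pyridine, THF, 0 °C
Reagents that add atoms: none
Why: Buffered HF·pyridine cleaves a secondary TES ether much faster than a secondary TBS ether, and the non-basic medium should spare the oxirane and prevent translactonisation to O6.

Step 14
Reactants: 19 6-hydroxy lactone (9-OTBS); 20 tigloyl chloride
Product: 21 6-O-tigloyl lactone (9-OTBS)
Conditions: pyridine, DMAP (cat.), CH2Cl2, 0 °C → rt
Reagents that add atoms: none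
Why: DMAP-catalysed acylation of the only free hydroxyl installs the ester, and the E geometry of the tigloyl unit, being the thermodynamic one, should be retained.

Step 15
Reactants: 21 6-O-tigloyl lactone (9-OTBS)
Product: 22 target CNP0165329.2
Conditions: HF·pyridine, THF, 0 °C → rt
Reagents that add atoms: none
Why: Fluoride-driven desilylation in a weakly acidic medium frees 9-OH without the base-induced acyl migration, conjugate addition or translactonisation that a basic fluoride source could trigger.

Compound list
1 | hepta-1,6-diyne | C#CCCCC#C | starting material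
2 | octa-2,7-diyn-1-ol | OCC#CCCCC#C | intermediate
3 | (2E)-oct-2-en-7-yn-1-ol | OC/C=C/CCCC#C | intermediate
4 | [(2S,3S)-3-(pent-4-yn-1-yl)oxiran-2-yl]methanol | OC[C@@H]1O[C@H]1CCCC#C | intermediate
5 | (2R,3R)-3-methyloct-7-yne-1,2-diol | OC[C@H](O)[C@H](C)CCCC#C | intermediate
6 | (2R,3R)-3-methyl-1-(triethylsilyloxy)oct-7-yn-2-ol (not isolated) | CC[Si](CC)(CC)OC[C@H](O)[C@H](C)CCCC#C | intermediate
7 | (2R,3R)-2-(tert-butyldimethylsilyloxy)-3-methyl-1-(triethylsilyloxy)oct-7-yne | CC[Si](CC)(CC)OC[C@H](O[Si](C)(C)C(C)(C)C)[C@H](C)CCCC#C | intermediate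
8 | dimethyl[(1E,6R,7R)-7-(tert-butyldimethylsilyloxy)-2,6-dimethyl-8-(triethylsilyloxy)oct-1-en-1-yl]alane (not isolated) | CC[Si](CC)(CC)OC[C@H](O[Si](C)(C)C(C)(C)C)[C@H](C)CCC/C(C)=C/[Al](C)C | intermediate
9 | (2E,7R,8R)-8-(tert-butyldimethylsilyloxy)-3,7-dimethyl-9-(triethylsilyloxy)non-2-en-1-ol | CC[Si](CC)(CC)OC[C@H](O[Si](C)(C)C(C)(C)C)[C@H](C)CCC/C(C)=C/CO | intermediate
10 | [(2R,3R)-3-{(4R,5R)-5-(tert-butyldimethylsilyloxy)-4-methyl-6-(triethylsilyloxy)hexyl}-3-methyloxiran-2-yl]methanol | CC[Si](CC)(CC)OC[C@H](O[Si](C)(C)C(C)(C)C)[C@H](C)CCC[C@@]1(C)O[C@@H]1CO | intermediate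
11 | (2S,3R)-3-{(4R,5R)-5-(tert-butyldimethylsilyloxy)-4-methyl-6-(triethylsilyloxy)hexyl}-3-methyloxirane-2-carbaldehyde | CC[Si](CC)(CC)OC[C@H](O[Si](C)(C)C(C)(C)C)[C@H](C)CCC[C@@]1(C)O[C@@H]1C=O | intermediate
12 | allenyltributylstannane (tributyl(propa-1,2-dienyl)stannane) | C=C=C[Sn](CCCC)(CCCC)CCCC | starting material
13 | (1R)-1-[(2R,3R)-3-{(4R,5R)-5-(tert-butyldimethylsilyloxy)-4-methyl-6-(triethylsilyloxy)hexyl}-3-methyloxiran-2-yl]buta-2,3-dien-1-ol | CC[Si](CC)(CC)OC[C@H](O[Si](C)(C)C(C)(C)C)[C@H](C)CCC[C@@]1(C)O[C@@H]1[C@H](O)C=C=C | intermediate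
14 | triethylsilyl ether of 13 at O6 (all centres as in 13) | CC[Si](CC)(CC)OC[C@H](O[Si](C)(C)C(C)(C)C)[C@H](C)CCC[C@@]1(C)O[C@@H]1[C@H](O[Si](CC)(CC)CC)C=C=C | intermediate
15 | (2R,3R)-2-(tert-butyldimethylsilyloxy)-3-methyl-6-{(2R,3R)-2-methyl-3-[(1R)-1-(triethylsilyloxy)buta-2,3-dien-1-yl]oxiran-2-yl}hexanal | O=C[C@H](O[Si](C)(C)C(C)(C)C)[C@H](C)CCC[C@@]1(C)O[C@@H]1[C@H](O[Si](CC)(CC)CC)C=C=C | intermediate
16 | nickelalactone: 4-alkylidene-1-oxa-2-nickelacyclopentan-5-one from 15 and CO2 (DBU ligands omitted, C7=C11 geometry labile, not isolated) | O=C[C@H](O[Si](C)(C)C(C)(C)C)[C@H](C)CCC[C@@]1(C)O[C@@H]1[C@H](O[Si](CC)(CC)CC)C=C1C[Ni]OC1=O | intermediate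
17 | 2-(cyclodecyl)acrylic acid: 8-hydroxy-9-OTBS-6-OTES-4,5-epoxygermacr-11(13)-en-12-oic acid, centres spatially as in 18 (not isolated) | OC(=O)C(=C)[C@H]1[C@H](O)[C@H](O[Si](C)(C)C(C)(C)C)[C@H](C)CCC[C@@]2(C)O[C@@H]2[C@@H]1O[Si](CC)(CC)CC | intermediate
18 | (4R,5R,6R,7S,8S,9R,10R)-9-(tert-butyldimethylsilyloxy)-4,5-epoxy-6-(triethylsilyloxy)germacr-11(13)-en-12,8-olide | C=C1C(=O)O[C@@H]2[C@H](O[Si](C)(C)C(C)(C)C)[C@H](C)CCC[C@@]3(C)O[C@@H]3[C@H](O[Si](CC)(CC)CC)[C@@H]12 | intermediate
19 | 9-(tert-butyldimethylsilyloxy)-4,5-epoxy-6-hydroxygermacr-11(13)-en-12,8-olide, all centres spatially as in 18 | C=C1C(=O)O[C@@H]2[C@H](O[Si](C)(C)C(C)(C)C)[C@H](C)CCC[C@@]3(C)O[C@@H]3[C@H](O)[C@@H]12 | intermediate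
20 | tigloyl chloride, (2E)-2-methylbut-2-enoyl chloride | C/C=C(\C)C(=O)Cl | starting material
21 | 9-(tert-butyldimethylsilyloxy)-4,5-epoxy-6-[(2E)-2-methylbut-2-enoyloxy]germacr-11(13)-en-12,8-olide, all centres spatially as in 18 | C=C1C(=O)O[C@@H]2[C@H](O[Si](C)(C)C(C)(C)C)[C@H](C)CCC[C@@]3(C)O[C@@H]3[C@H](OC(=O)/C(C)=C/C)[C@@H]12 | intermediate
22 | (4R,5R,6R,7S,8S,9R,10R)-4,5-epoxy-9-hydroxy-6-[(2E)-2-methylbut-2-enoyloxy]germacr-11(13)-en-12,8-olide (CNP0165329.2) | C=C1C(=O)O[C@@H]2[C@H](O)[C@H](C)CCC[C@@]3(C)O[C@@H]3[C@H](OC(=O)/C(C)=C/C)[C@@H]12 | target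

Total step count: 15. Longest linear sequence: 15 steps (from hepta-1,6-diyne).

Steps most likely to fail

1. Step 12 (labelled).
What may go wrong:
- Intermolecular allylation (oligomerisation) may outrun the ten-membered closure.
- Addition may run through the Z σ-allyl form and lead into the syn (cis-lactone) series.
- DBU may epimerise C9.
- The TBS group may migrate from O9 to the newly formed O8 alkoxide.

Fallback by known chemistry, from 14 back to 18: addition of Br2 (CH2Cl2, −78 °C) to the terminal allene gives the 2,3-dibromoalkene F1, whose alkene geometry is irrelevant. Swern oxidation of its primary TES ether gives the dibromo aldehyde F2. Reduction of the allylic bromide by CrCl2 (THF, high dilution) triggers an intramolecular 2-bromoallylation of the Nozaki–Hiyama type. This reaction is anti-selective and γ-selective, and it closes the cyclodecane to the 1-bromovinyl carbinol F3. Carbonylative lactonisation of the vinyl bromide (Pd(PPh3)4, CO, Et3N, THF, 60 °C) then gives 18.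

2. Step 9.
What may go wrong:
- Facial selectivity may be poor if the controller and the epoxy aldehyde are mismatched.
- Propargyl transfer may compete with allenyl transfer.
- The boron Lewis acid may open the oxirane.

Fallback under substrate control, from 11 back to 13: HC≡CMgBr (THF, −78 °C) gives the C6-epimeric propargylic alcohols F4, and Dess–Martin oxidation gives the epoxy ynone F5. Reduction with Zn(BH4)2 (Et2O, −20 °C) through the chelate between oxirane oxygen and carbonyl oxygen delivers hydride to the open face and gives the erythro (6R)-propargylic alcohol F6. Crabbé homologation ((CH2O)n, CuBr, i-Pr2NH, dioxane, reflux) converts the terminal alkyne into the allene 13.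

3. Step 6.
What may go wrong:
- The primary TES ether may be lost to the Lewis-acidic aluminium and zirconium species.
- Methyl delivery may not be fully regioselective.

Fallback without carbometalation, from 7 back to 9: n-BuLi and (CH2O)n give the propargylic alcohol F7. Hydroxyl-directed hydroalumination with NaAlH2(OCH2CH2OMe)2 followed by I2 gives the (Z)-3-iodoallylic alcohol F8. Me2CuLi (Et2O, 0 °C) replaces iodine by methyl with retention and gives 9.

Further compounds
F1 | step 12 | 2,3-dibromoalkene from 14 (C13H2Br–C11Br=C7H, E/Z mixture, other centres as in 14) | CC[Si](CC)(CC)OC[C@H](O[Si](C)(C)C(C)(C)C)[C@H](C)CCC[C@@]1(C)O[C@@H]1[C@H](O[Si](CC)(CC)CC)C=C(Br)CBr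
F2 | step 12 | dibromo aldehyde (C8 aldehyde of F1) | O=C[C@H](O[Si](C)(C)C(C)(C)C)[C@H](C)CCC[C@@]1(C)O[C@@H]1[C@H](O[Si](CC)(CC)CC)C=C(Br)CBr
F3 | step 12 | 7-(1-bromovinyl)-8-hydroxy-9-OTBS-6-OTES-4,5-epoxycyclodecane, centres spatially as in 17 | C=C(Br)[C@H]1[C@H](O)[C@H](O[Si](C)(C)C(C)(C)C)[C@H](C)CCC[C@@]2(C)O[C@@H]2[C@@H]1O[Si](CC)(CC)CC
F4 | step 9 | propargylic alcohols, epimeric at C6 | CC[Si](CC)(CC)OC[C@H](O[Si](C)(C)C(C)(C)C)[C@H](C)CCC[C@@]1(C)O[C@@H]1C(O)C#C
F5 | step 9 | epoxy ynone (C6 ketone) | CC[Si](CC)(CC)OC[C@H](O[Si](C)(C)C(C)(C)C)[C@H](C)CCC[C@@]1(C)O[C@@H]1C(=O)C#C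
F6 | step 9 | (6R)-propargylic alcohol, erythro to the oxirane | CC[Si](CC)(CC)OC[C@H](O[Si](C)(C)C(C)(C)C)[C@H](C)CCC[C@@]1(C)O[C@@H]1[C@H](O)C#C
F7 | step 6 | (7R,8R)-8-(tert-butyldimethylsilyloxy)-7-methyl-9-(triethylsilyloxy)non-2-yn-1-ol | CC[Si](CC)(CC)OC[C@H](O[Si](C)(C)C(C)(C)C)[C@H](C)CCCC#CCO
F8 | step 6 | (2Z,7R,8R)-8-(tert-butyldimethylsilyloxy)-3-iodo-7-methyl-9-(triethylsilyloxy)non-2-en-1-ol | CC[Si](CC)(CC)OC[C@H](O[Si](C)(C)C(C)(C)C)[C@H](C)CCC/C(I)=C/CO
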